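The runs are simulated on assumed constants; noise was put on by code.

We leave both flasks on their programmes and add no extra capture agent. Monday's flask turns on one number.

| flask | starting material | capture agent | temperature | remark | time |
|---|---|---|---|---|---|
| teal | 0.23 M (in portions, 4) | 0.46 M | −32 °C | run made earlier; portions every 25 h |  |
| grey | 0.35 M (in portions, 4) | 0.46 M | −16 °C | run made earlier; portions every 25 h |  |
| Friday's | 0.46 M (in portions, 4) | 0.460 M |  | at −10 °C throughout; the portions of starting material follow each other after 25 h, the first at the start | 1.2 d |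
| Monday's | 0.46 M (in portions, 4) | 0.460 M |  | at −40 °C until 2.5 d, from then on at −10 °C; the portions of starting material follow each other after 25 h, the first at the start | 5.0 d |

- teal (time / d: target / %, trapped intermediate / %): 0.833: 1, 7; 1.67: 2, 13; 2.50: 1, 20; 3.00: 3, 22; 4.00: 4, 31; 5.00: 5, 29
- grey (time / h: target / %, trapped intermediate / %): 3.00: 5, 2; 5.00: 8, 5; 8.00: 7, 1; 12.0: 5, 4; 20.0: 11, 2; 40.0: 14, 8

(each reading ± 1.5 percentage points)

- percentages count the whole charge, also what has not yet gone in

1. which one finishes higher in share of target in all that became target or trapped intermediate ("neither" within 2 percentage points) (Friday's / Monday's / neither)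
2. share of target in all that became target or trapped intermediate, Friday's
3. share of target in all that became target or trapped intermediate, Monday's

1. Teal read 20.0 % trapped intermediate at 2.50 d. We call this the cold debt: trapped intermediate, in percent of the whole charge, standing when a flask warms.

2. Monday's has teal's [capture agent] and portion timing, so we carry the percentage over. It is rough, since Monday's stands colder, at −40 °C, and its charge is twice teal's. Friday's never changes temperature, so the cold debt does not apply to it.

3. In grey's last reading, 2 of 4 portions were in, and target plus trapped intermediate made 44.0 % of that.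

4. Across grey's readings, target took 69.4 % of the two. This share, the selectivity, is probably low for −10 °C.

5. We reckon that the rest of Monday's charge adds 35.2 % of products, so we expect 44.3 % for Monday's. Friday's should stand near 69.4 %, higher than Monday's.

The forecast said Friday's, with 85 % and 70 %, from “turning perhaps 10% of the charge” while cold, where we carry 20.0 %.

The flasks give 85.1 % for Friday's and 50.5 % for Monday's, so Friday's finishes higher.

    starting material ⇌ intermediate C (k = 1.60 × 10⁻⁴ min⁻¹, Ea = 74.0 kJ mol⁻¹)
    starting material ⇌ intermediate B (K = 14.0, k = 0.00450 min⁻¹, Ea = 78.0 kJ mol⁻¹, ΔH = −66.0 kJ mol⁻¹)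
    intermediate B → decomposed reagent (k = 6.70 × 10⁻⁴ min⁻¹, Ea = 75.0 kJ mol⁻¹)
    intermediate B ⇌ intermediate C (K = 9.80, k = 3.10 × 10⁻⁵ min⁻¹, Ea = 91.0 kJ mol⁻¹, ΔH = −39.0 kJ mol⁻¹)
    capture agent + intermediate B → trapped intermediate (k = 0.00120 M⁻¹ min⁻¹, Ea = 50.0 kJ mol⁻¹)
    starting material → intermediate A (k = 1.10 × 10⁻⁴ min⁻¹, Ea = 85.0 kJ mol⁻¹)
    intermediate A → target (k = 2.30 × 10⁻⁴ min⁻¹, Ea = 88.0 kJ mol⁻¹)
    (constants at −40 °C)

Monday's debt stood at 21.1 % at 2.50 d, and warming added 3.3 percentage points more. The difference in temperature programme is the main reason the two flasks part: with it taken away, Friday's gives 2.13 % instead of 85.1 %. Scaling our debt by [capture agent] gives 33.9 % for the neighbour charged with 0.78 M. With Monday's target and warm gain in trapped intermediate, that makes 40.0 %. The neighbour gives 38.6 %.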